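**Assumptions (one line):** the C10 epimers from step 7 are chromatographically separable, and (S)-Me-CBS gives the (S)-carbinol, with the alkynyl group acting as the small group. The catalyst enantiomer is swapped if the opposite sense is found.

## Retrosynthetic overview
1. Anabsin comes from the C3'=C4' alkene of an absinthin-type bis-guaianolide (16) by hydroxyl-directed exo-epoxidation and retentive C10'–OH cycloetherification. This closes the THF ring last and installs the C3'-OH.
2. Compound 16 is the endo, head-to-head [4+2] homodimer of one cyclopentadienyl guaianolide (15). This step forms the norbornane and the extra cyclopentane and sets four stereocenters.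
3. Compound 15 comes from enone 13 by Luche reduction and dehydration. Enone 13 comes from Pauson–Khand closure of 1,8-enyne 12, which builds the cyclopentenone and the cycloheptane in one step.
4. Compound 12 comes from the trans,trans-lactone 10, made by tandem cuprate addition and methylation of (S)-5-propynylbutenolide 7. Butenolide 7 comes from RCM of acrylate 6, which comes from the CBS-reduced ynenone 3. The single catalytic asymmetric event (step 2) fixes the absolute configuration of the whole lactone.
5. Ring order: lactone, then 5- and 7-rings together (Pauson–Khand), then the two [4+2] rings, then the THF ring.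

## Route

**Step 1**
Reactants: 1 N-methoxy-N-methylacrylamide (C=CC(=O)N(C)OC); 2 prop-1-ynylmagnesium bromide (CC#C[Mg]Br)
Product: 3 hex-1-en-4-yn-3-one (C=CC(=O)C#CC)
Conditions: THF, −78 → 0 °C; aq. NH4Cl
Reagents that add atoms: none (both atom-contributing partners are numbered reactants)
Why: Weinreb ketone synthesis; the chelated tetrahedral intermediate prevents over-addition and the product is achiral.

**Step 2**
Reactants: 3
Product: 4 (S)-hex-1-en-4-yn-3-ol (CC#C[C@@H](O)C=C)
Conditions: (S)-Me-CBS (10 mol %), catecholborane (1.5 equiv), toluene, −78 °C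
Reagents that add atoms: none (hydride only)
Why: Corey–Bakshi–Shibata reduction; the oxazaborolidine delivers hydride to one enantioface and the linear alkynyl acts as the small group, setting the first stereocenter (C6) with metal-free catalysis.

**Step 3**
Reactants: 4; 5 acryloyl chloride (C=CC(=O)Cl)
Product: 6 (S)-hex-1-en-4-yn-3-yl acrylate (CC#C[C@@H](OC(=O)C=C)C=C)
Conditions: Et3N, cat. DMAP, CH2Cl2, 0 °C
Reagents that add atoms: none (acryloyl chloride is numbered reactant 5)
Why: Schotten–Baumann-type esterification; the carbinol stereocenter is untouched.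

**Step 4**
Reactants: 6
Product: 7 (S)-5-(prop-1-yn-1-yl)furan-2(5H)-one (CC#C[C@H]1OC(=O)C=C1)
Conditions: Hoveyda–Grubbs II (5 mol %), CH2Cl2 (0.01 M), 40 °C
Reagents that add atoms: none (ethylene is lost)
Why: Ring-closing metathesis of the acrylate and the vinyl group gives the γ-substituted butenolide with the stereocenter retained.

**Step 5**
Reactants: 7; 8 2-(2-bromoethyl)-2-methyl-1,3-dioxolane (CC1(CCBr)OCCO1)
Product: 9 (3S,4S,5S)-3-methyl-4-[2-(2-methyl-1,3-dioxolan-2-yl)ethyl]-5-(prop-1-yn-1-yl)oxolan-2-one (CC#C[C@H]1OC(=O)[C@@H](C)[C@@H]1CCC2(C)OCCO2)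
Conditions: 8 + t-BuLi, Et2O, −78 °C, then CuI to give R2CuLi; add 7 at −78 °C; then HMPA, MeI, −78 → −20 °C
Reagents that add atoms: methyl iodide (CI)
Why: Tandem 1,4-addition/enolate alkylation; the cuprate adds anti to the C5 alkynyl (sets C7) and MeI alkylates anti to the new C7 substituent (sets C11), giving the all-trans lactone found in the target.

**Step 6**
Reactants: 9
Product: 10 (3S,4S,5S)-3-methyl-4-(3-oxobutyl)-5-(prop-1-yn-1-yl)oxolan-2-one (CC#C[C@H]1OC(=O)[C@@H](C)[C@@H]1CCC(C)=O)
Conditions: PPTS, acetone/H2O, 60 °C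
Reagents that add atoms: water (O)
Why: Acid-catalysed ketal hydrolysis unmasks the C10 methyl ketone; the lactone, alkyne and stereocenters are unaffected.

**Step 7**
Reactants: 10; 11 vinylmagnesium bromide (C=C[Mg]Br)
Product: 12 (3S,4S,5S)-4-(3-hydroxy-3-methylpent-4-en-1-yl)-3-methyl-5-(prop-1-yn-1-yl)oxolan-2-one, C10 epimeric mixture (CC#C[C@H]1OC(=O)[C@@H](C)[C@@H]1CCC(C)(O)C=C)
Conditions: CeCl3 (anhydrous), THF, −78 °C
Reagents that add atoms: none (vinylmagnesium bromide is numbered reactant 11)
Why: Organocerium 1,2-addition is chemoselective for the ketone over the lactone and creates the C10 tertiary carbinol as about 1:1 epimers, which are separated at step 8.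

**Step 8**
Reactants: 12
Product: 13 10-hydroxyguai-4-en-3-one-6,12-olide (CC1=C2[C@H]3OC(=O)[C@@H](C)[C@@H]3CC[C@](C)(O)[C@@H]2CC1=O)
Conditions: Co2(CO)8 (10 mol %), TMTU, CO (1 atm), 1,2-DCE, 75 °C; chromatographic removal of the C10-epimeric enone
Reagents that add atoms: carbon monoxide ([C-]#[O+])
Why: Intramolecular Pauson–Khand of the 1,8-enyne forms the C1–C5, C2–C3 and C3–C4 bonds, so the cyclopentenone and cycloheptane close together with the alkyne Me ending up on C4; C1 is set in the cobaltacycle, and it is a γ-position of the enone, so an epimer can be equilibrated with DBU if needed.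

**Step 9**
Reactants: 13
Product: 14 allylic alcohol at C3 (epimeric at C3): CC1=C2[C@H]3OC(=O)[C@@H](C)[C@@H]3CC[C@](C)(O)[C@@H]2CC1O
Conditions: NaBH4, CeCl3·7H2O, MeOH, −20 °C
Reagents that add atoms: none (hydride only)
Why: Luche 1,2-reduction leaves the tetrasubstituted alkene and the lactone intact; the C3 configuration is irrelevant because it is removed in the next step.

**Step 10**
Reactants: 14
Product: 15 10-hydroxyguaia-2,4-dien-6,12-olide (artabsin-type cyclopentadiene): CC1=C2[C@H]3OC(=O)[C@@H](C)[C@@H]3CC[C@](C)(O)[C@@H]2C=C1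
Conditions: Burgess reagent (1.5 equiv), benzene, 25 °C, 2 h; used without heating
Reagents that add atoms: none (the sulfamate by-products are lost)
Why: Syn-Ei dehydration (Burgess) of the secondary allylic cyclopentenol with the cis C2–H gives the C2=C3/C4=C5 diene regiospecifically, and the more hindered tertiary C10–OH reacts more slowly.

**Step 11**
Reactants: 15 (two molecules)
Product: 16 bis-guaianolide DA dimer, the absinthin skeleton: CC1=C2[C@H]3OC(=O)[C@@H](C)[C@@H]3CC[C@](C)(O)[C@@H]2[C@H]2[C@@H](C=C5C)[C@@H]4[C@]5([C@H]6OC(=O)[C@@H](C)[C@@H]6CC[C@]4(C)O)[C@@H]12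
Conditions: neat or 1 M in PhMe, 40 °C, sealed tube, dark, 3–6 d (alternatively 10 kbar, 25 °C)
Reagents that add atoms: none
Why: Proposed new method: one molecule of 15 reacts through its C2'=C3'–C4'=C5' diene and the other through its C2=C3 bond as dienophile, endo and head-to-head, as in cyclopentadiene → endo-dicyclopentadiene dimerization. Both partners are attacked on the face syn to H1 and anti to the C10 carbinol, which fixes C2, C3, C2' and C5'. The C2–C2' bond joins the two large-coefficient termini, and the C3–C5' bond closes the norbornane. The closest known reaction is cyclopentadiene dimerization, which has not been shown on a fully elaborated 10-hydroxyguaia-2,4-dienolide.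

**Step 12**
Reactants: 16
Product: 17 anabsin (target)
Conditions: mCPBA (1.1 equiv), NaHCO3, CH2Cl2, 0 °C; then CSA (0.2 equiv), 25 °C
Reagents that add atoms: meta-chloroperbenzoic acid (OOC(=O)c1cccc(Cl)c1), which donates O
Why: The C10'-OH, which sits over the exo face of the norbornene, directs Henbest-type exo epoxidation of C3'=C4' (the hindered tetrasubstituted C4=C5 alkene is untouched). Acid then ionizes the tertiary C4'–O bond, and the exo C10'-OH captures C4' from the same face in a 5-exo cyclization, giving the cis-exo ether and C3'-OH with net retention at C4'.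

## Compound list
1 | N-methoxy-N-methylacrylamide | C=CC(=O)N(C)OC | starting material
2 | prop-1-ynylmagnesium bromide | CC#C[Mg]Br | starting material
3 | hex-1-en-4-yn-3-one | C=CC(=O)C#CC | intermediate
4 | (S)-hex-1-en-4-yn-3-ol | CC#C[C@@H](O)C=C | intermediate
5 | acryloyl chloride | C=CC(=O)Cl | starting material
6 | (S)-hex-1-en-4-yn-3-yl acrylate | CC#C[C@@H](OC(=O)C=C)C=C | intermediate
7 | (S)-5-(prop-1-yn-1-yl)furan-2(5H)-one | CC#C[C@H]1OC(=O)C=C1 | intermediate
8 | 2-(2-bromoethyl)-2-methyl-1,3-dioxolane | CC1(CCBr)OCCO1 | starting material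
9 | (3S,4S,5S)-3-methyl-4-[2-(2-methyl-1,3-dioxolan-2-yl)ethyl]-5-(prop-1-yn-1-yl)oxolan-2-one | CC#C[C@H]1OC(=O)[C@@H](C)[C@@H]1CCC2(C)OCCO2 | intermediate
10 | (3S,4S,5S)-3-methyl-4-(3-oxobutyl)-5-(prop-1-yn-1-yl)oxolan-2-one | CC#C[C@H]1OC(=O)[C@@H](C)[C@@H]1CCC(C)=O | intermediate
11 | vinylmagnesium bromide | C=C[Mg]Br | starting material
12 | (3S,4S,5S)-4-(3-hydroxy-3-methylpent-4-en-1-yl)-3-methyl-5-(prop-1-yn-1-yl)oxolan-2-one (C10 epimer mixture) | CC#C[C@H]1OC(=O)[C@@H](C)[C@@H]1CCC(C)(O)C=C | intermediate
13 | 10-hydroxyguai-4-en-3-one-6,12-olide | CC1=C2[C@H]3OC(=O)[C@@H](C)[C@@H]3CC[C@](C)(O)[C@@H]2CC1=O | intermediate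
14 | 3,10-dihydroxyguai-4-en-6,12-olide (C3 epimers) | CC1=C2[C@H]3OC(=O)[C@@H](C)[C@@H]3CC[C@](C)(O)[C@@H]2CC1O | intermediate
15 | 10-hydroxyguaia-2,4-dien-6,12-olide | CC1=C2[C@H]3OC(=O)[C@@H](C)[C@@H]3CC[C@](C)(O)[C@@H]2C=C1 | intermediate
16 | absinthin-type bis-guaianolide DA dimer | CC1=C2[C@H]3OC(=O)[C@@H](C)[C@@H]3CC[C@](C)(O)[C@@H]2[C@H]2[C@@H](C=C5C)[C@@H]4[C@]5([C@H]6OC(=O)[C@@H](C)[C@@H]6CC[C@]4(C)O)[C@@H]12 | intermediate
17 | anabsin | CC1=C2[C@H]3OC(=O)[C@@H](C)[C@@H]3CC[C@](C)(O)[C@@H]2[C@H]2[C@@H]3[C@@H]4[C@]5([C@H]6OC(=O)[C@@H](C)[C@@H]6CC[C@]4(C)O[C@@]5(C)[C@H]3O)[C@@H]12 | target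

## Totals
Total steps: 12. Longest linear sequence: 12.

## Three steps most likely to fail
1. **Step 11 (proposed new [4+2] homodimerization).** Competing 1,5-H-shift diene isomers, the wrong regiochemistry or an exo mode could give mixtures.
   - Fallback: a visible-light photoredox radical-cation [4+2] homodimerization of 15 (Ru(bpz)3 or triarylaminium catalysis), a different mechanism that is known for electron-rich dienes.
2. **Step 8 (Pauson–Khand closure of the seven-membered ring).** The 1,8-enyne is a hard case and propargylic Nicholas-type ionization is a risk.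
   - Fallback: intermolecular Pauson–Khand of alkyne 10 with ethylene to give the 2-methyl-3-alkylcyclopentenone, then a base-mediated intramolecular aldol of the enone γ-position onto the C10 methyl ketone, which forms C1–C10 and the tertiary alcohol and avoids the vinyl addition of step 7.
3. **Step 12 (exo-epoxidation and retentive etherification).** Wagner–Meerwein rearrangement of the norbornyl cation or attack on the C4=C5 alkene could compete.
   - Fallback: exo-selective OsO4/NMO dihydroxylation of C3'=C4' to the cis-exo diol, then Sc(OTf)3-promoted ionization of the C10' tertiary alcohol and capture by the C4'-OH to form the THF ring.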